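Percentage points of excess are the unit of this question, so ask of each setting how many of them it moves.

the same everywhere: left-handed substrate 0.20 M; right-handed substrate 0.20 M; racemization catalyst 2.4 mM; impurity 0.45 mM
- Friday's: reagent 0.80 M (fed, over 3.0 d); free catalyst 0.035 mM; run made earlier; the fed solution adds 0.20 times the starting volume
- Saturday's: reagent 0.80 M (fed, over 3.0 d); free catalyst 0.11 mM; run made earlier; the fed solution adds 0.20 times the starting volume
- elm: reagent 0.800 M (fed, over 3.0 d); free catalyst 0.10 mM; the fed solution adds 0.20 times the starting volume; time 3.0 d
- ash: reagent 0.800 M (fed, over 3.0 d); free catalyst 0.030 mM; the fed solution adds 0.20 times the starting volume; time 3.0 d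

| run | time / h | left-handed product / % | right-handed product / % | left-handed substrate / % |
|---|---|---|---|---|
| Friday's | 8.00 | 0 | 0 | 49.8 |
| Friday's | 15.0 | 0.7 | 0.8 | 49.6 |
| Friday's | 25.0 | 1.0 | 0.3 | 48.8 |
| Friday's | 30.0 | 1.7 | 0.8 | 49.5 |
| Friday's | 40.0 | 2.3 | 1.2 | 48.1 |
| Friday's | 48.0 | 2.5 | 0.8 | 48.7 |
| Saturday's | 3.00 | 0 | 0 | 49.3 |
| Saturday's | 10.0 | 0.8 | 0.4 | 49.6 |
| Saturday's | 20.0 | 2.7 | 1.5 | 48.9 |
| Saturday's | 30.0 | 4.9 | 2.1 | 46.3 |
| Saturday's | 40.0 | 6.2 | 3.2 | 45.1 |
| Saturday's | 48.0 | 7.1 | 3.3 | 45.9 |

(each reading ± 0.5 percentage points)

- which of the two ends with the higher excess of left-handed product over right-handed product in the product ("neither" if they lie within 2 percentage points) (elm / ash / neither)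
- excess of left-handed product over right-handed product in the product at the end, elm
- excess of left-handed product over right-handed product in the product at the end, ash

- free catalyst is single-handed; left-handed substrate and right-handed substrate are mirror images of each other, charged as a racemate, each of them at the stated concentration
- every charge counts on the volume at the start, and the solution that is fed holds the whole dose
- what may be going on: free catalyst -> spent catalyst A; racemization catalyst + impurity -> spent catalyst B; reagent + free catalyst + left-handed substrate -> free catalyst + left-handed product; reagent + free catalyst + right-handed substrate -> free catalyst + right-handed product; left-handed substrate + racemization catalyst <-> right-handed substrate + racemization catalyst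
- an excess is the difference of the two amounts in percent of their sum
- an excess is below zero if the other one leads

Start with free catalyst, whose charges in elm and ash differ by 0.523 in their logarithms. Both product-forming steps carry free catalyst and reagent as factors, so these cancel in the ratio of left-handed to right-handed product, along with the decay of free catalyst and the feeding of reagent. Friday's and Saturday's runs test this, their charges differing by 0.497 in the same logarithm. Summed over its readings, Friday's run gives 8.20% against 3.90%, and Saturday's run 21.7% against 10.5%; the logarithms of those ratios differ by 0.00748.

Next comes racemization, since the ratio holds steady while the substrates stay level. Saturday's left-handed substrate reads 45.9% at 48.0 h; an even split of what remains is 44.8%, and the charge minus the left-handed product, unreplaced, is 42.9%. So Saturday's reading lies nearer the even split.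

What must be known well is the selectivity factor, the ratio of left-handed to right-handed product while the substrates stay level. Pooling both runs, my reading of the factor is 2.08, and the logarithm to base ten of the selectivity factor is 0.317, with 0.5 percentage points on each reading. The excess is that ratio less one, over the ratio plus one, so its slope per unit of logarithm is 1.01 here, and a step of 0.0100 in the logarithm moves the excess by 1 point. My factor gives 35.0% for both flasks, so neither leads.

The forecast answers neither, with 35% for elm and 36% for ash: “The catalyst dies, not the substrate.”

The flasks give neither: 36.3% for elm and 36.3% for ash.

    free catalyst → spent catalyst A (k = 8.30 × 10⁻⁶ s⁻¹)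
    racemization catalyst + impurity → spent catalyst B (k = 1.70 M⁻¹ s⁻¹)
    reagent + free catalyst + left-handed substrate → free catalyst + left-handed product (k = 0.0900 M⁻² s⁻¹)
    reagent + free catalyst + right-handed substrate → free catalyst + right-handed product (k = 0.0420 M⁻² s⁻¹)
    left-handed substrate + racemization catalyst ⇌ right-handed substrate + racemization catalyst, rate k5*[racemization catalyst]*[left-handed substrate] forward; the back reaction follows from the equilibrium constant (k = 0.0920 M⁻¹ s⁻¹)

Now take elm read later, at 5.0 d, with all amounts held. The same logarithm, 0.317, applies, since the length of the run cancels as before. It expects an excess of 35.0% again, and 10.9% of left-handed product beside the 5.26% of right-handed product in that flask. That flask holds 11.2% of left-handed product, with left-handed substrate at 41.7% and right-handed substrate at 41.8%, and its excess is 36.3%.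

(The runs were computed for substances that don't exist; the scatter is artificial.)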